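## The problem

The target **28** is a trans-fused 3a,4,5,7a-tetrahydro-1H-indene. A cyclopentene (C1, C2=C3, C3a, C7a) is joined to a cyclohexene (C3a, C4, C5, C6=C7, C7a), numbered so that the carboxyl sits on C4. It has five stereocentres. C1 (methyl), C7a and C3a form a contiguous all-trans triad on the five-membered ring. C4 (methyl, CO2H) and C5 (ethyl, phenylbutadienyl) are adjacent all-carbon quaternary centres, with the carboxyl cis to H-3a and cis to the dienyl group. The triad can be set by substrate control on a cyclopentenone, but the two quaternary carbons cannot be reached by an external reagent; they must be formed intramolecularly and their configuration relayed from the ring. The (1E,3E)-4-phenylbutadienyl group is sensitive to acid, oxidants and electrophiles and should come last. The acid is tertiary and flanked by a quaternary carbon, so an ester there could hardly be cleaved; the acid must emerge free, and once free it would capture a hydroxymethyl group on C5 as a γ-lactone. The enabling feature is that O=C–C4–C5–C6=C7 is a γ,δ-unsaturated acid, the retron of an ester-enolate Claisen rearrangement, and that the acid carbon and C7 are 1,5-related and can first be tied together as a δ-lactone.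

## Retrosynthesis

**28 to 25 and 26.** The C1′=C2′ bond of the side chain is cut last (Horner–Wadsworth–Emmons), giving the neopentyl aldehyde **25** and the cinnamyl phosphonate **26**. Cutting here keeps the diene out of every earlier step, and a phosphonate is preferred to a phosphonium ylide for E selectivity. The forward step must olefinate a hindered aldehyde beside a free carboxylate, so an excess of the phosphonate anion is required.

**25 to 24.** The aldehyde is masked as a dimethyl acetal. An alcohol at this position was rejected: a C5 hydroxymethyl group cis to the C4 acid would lactonise on release, and the lactone has the wrong oxidation pattern. The acetal survives base and heat and is removed in one mild step.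

**24 to 21.** The C4–C5 bond is cut and the C7–O bond re-formed, which turns the carbocycle into the trans-fused δ-lactone **21** with a trisubstituted alkenyl group on C7 (ester-enolate Claisen transform). This cut removes both quaternary centres at once and replaces them by one tertiary carbinol centre and an alkene geometry. Cutting C5–C6 or C3a–C4 instead would leave one quaternary centre to be made separately. The forward reaction must pass through a boat-like transition state.

**21 to 19.** The C7–CH3 bond and the lactone C–O bond are cut, giving the alkenyl ketone **19** and a methyl-metal reagent. The alternative order (methyl ketone plus alkenyl nucleophile) was rejected: the larger alkenyl reagent should enter from the less hindered side of the carbonyl, flanked only by the C1 methyl, which gives the C7 epimer that cannot rearrange. With methyl as the nucleophile the same preference gives the required epimer.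

**19 to 12 and 16.** The C6–C7 bond is cut, giving aldehyde **12** and alkenyl bromide **16** (used as its lithium derivative **17**), with an oxidation of the intermediate alcohol **18**. The bromide comes in two steps from 2-ethylacrolein **13**, through bromoenal **15**, with the ethyl group cis to the metal-bearing carbon.

**12 to 8 and 2.** The C3a–C4 bond is cut (Mukaiyama–Michael transform), giving enone **8** and the propanoate ketene acetal **2**. The silyl enol ether **9** becomes the enol triflate **10**, whose reduction places the alkene at C2=C3. The vinyl group on C7a is a latent formyl group; it is cleaved at the triflate stage (**11**), where it is the only electron-rich alkene. An allylic-ester Claisen route to C3a was set aside because it depends on a cyclopentenone reduction of uncertain facial selectivity.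

**8 to 3.** The C3–ethyl, C1–methyl and C7a–vinyl bonds are cut. Enone **8** comes from iodoenone **7** by cross-coupling, **7** from enone **6**, and **6** from ketone **5**, the product of conjugate vinyl addition and enolate methylation on (S)-4-silyloxycyclopentenone **3**. The silyloxy group directs the vinyl group and is then eliminated, so the stereocentre of **3** is transferred to C7a.

## Roads not taken

**Alternative 1:** The cut is C3–C3a of the cyclopentene. Zerovalent nickel, generated at a cathode, inserts into the C–I bond of the acyclic (Z)-iodoalkene **A1**, and the alkenylnickel adds 5-exo to the tethered (E)-enoate to give cyclopentene **A2**.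
- Merits: the C3 ethyl group and the C2=C3 alkene are fixed by the iodoalkene, so iodination, cross-coupling and triflate reduction (steps 4, 5, 7 and 9 here) are not needed, and the base-sensitive enones **6**–**8** are avoided.
- Weak points: C1 and C7a must be set in an open chain; C3a arises by 1,2-induction only; **A2** carries an acetate arm and a masked methyl ketone, which leads to the order of addition at C7 judged unfavourable above.
- Comparison: this is a different front end, not a different answer to the main problem, since the quaternary pair and the six-membered ring are untouched. It may well be shorter for the cyclopentene. The chosen plan sets against it a triad built entirely by ring-controlled steps and a formyl group at C7.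

**Alternative 2:** The cuts are C3a–C7a, C1–C2 and C2–C3. A cobalt-carbonyl-mediated Pauson–Khand reaction of enyne **A3** closes both rings and gives enone **A4**.
- Merits: three C–C bonds and two rings in one step, which the chosen plan cannot match.
- Weak points: the C4/C5 quaternary pair must already be present in **A3**, made in an open chain with full control, so the hardest problem is moved and not solved. The alkyne is flanked by a quaternary carbon, the alkene partner is a 1,3-diene, and a six-membered ring must close. C7a and C1 are controlled only by the remote pair. **A4** has the alkene at C3=C3a and a C2 ketone, so a reductive transposition with late setting of C3a is still needed, and its silyloxymethyl group leads back to the lactonisation problem.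
- Comparison: the chosen key step forms one bond and one ring only, but it creates both quaternary centres in that step and derives their configuration from a ring stereocentre.

**Alternative 3:** The cut is C5–C6. Zerovalent palladium inserts into the (Z)-alkenyl iodide **A5**, 6-exo carbopalladation of the trisubstituted alkene creates C5, and β-hydride elimination unveils the diene, giving ester **A6**.
- Merits: the diene arises in the ring-forming step, so the end of the synthesis is two steps shorter than here; this is a real advantage.
- Weak points: the C4 quaternary centre must be set beforehand on a side arm, and it is the only control element for C5, although its methyl and ester groups differ little in size. A quaternary carbon must form next to a quaternary carbon by insertion into a hindered alkene. **A6** is the methyl ester of a very hindered acid, which must be cleaved in the presence of the diene.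
- Comparison: the chosen plan sets against the shorter end game a rearrangement that forms C4 and C5 together with a defined relay and releases the acid free.

Key step: step 15

## Route

Assumptions: compounds **1**, **3**, **13** and **26** and the reagents in the Conditions lines are commercial. The tetrahydroindene numbering of **28** is used for all intermediates. The C4 centre of the propanoate arm is carried as a mixture of epimers from **9** to **21**.

Step 1
Reactants: 1 methyl propanoate
Product: 2 1-methoxy-1-(trimethylsilyloxy)prop-1-ene
Conditions: LiN(iPr)2, THF, −78 °C; Me3SiCl, −78 °C to rt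
Reagents that add atoms: chlorotrimethylsilane, C[Si](C)(C)Cl
Why: Kinetic ester enolisation and O-silylation give the silyl ketene acetal; its alkene geometry is without consequence because C4 becomes planar again in 22.

Step 2
Reactants: 3 (S)-4-(tert-butyldimethylsilyloxy)cyclopent-2-en-1-one
Product: 5 all-trans 4-(tert-butyldimethylsilyloxy)-2-methyl-3-vinylcyclopentan-1-one, via bromomagnesium enolate 4 (not isolated)
Conditions: CH2=CHMgBr, CuBr·SMe2 (cat.), THF, −78 °C; then MeI, DMPU, −78 to −30 °C
Reagents that add atoms: vinylmagnesium bromide, C=C[Mg]Br; iodomethane, CI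
Why: Copper-catalysed conjugate addition puts the vinyl group anti to the silyloxy group, and enolate 4 is methylated anti to the new vinyl group (three-component coupling), which sets C7a and C1 trans. Any cis-methyl epimer is corrected in step 3.

Step 3
Reactants: 5 all-trans 4-(tert-butyldimethylsilyloxy)-2-methyl-3-vinylcyclopentan-1-one
Product: 6 trans-5-methyl-4-vinylcyclopent-2-en-1-one
Conditions: DBU, CH2Cl2, 0 °C
Reagents that add atoms: none
Why: E1cB loss of the silanol from the β-silyloxy ketone gives the enone and leaves the stereochemical information of 3 at C7a; the α′ centre C1 settles trans. Exposure is kept short because H-7a is doubly allylic.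

Step 4
Reactants: 6 trans-5-methyl-4-vinylcyclopent-2-en-1-one
Product: 7 trans-2-iodo-5-methyl-4-vinylcyclopent-2-en-1-one
Conditions: I2, pyridine, CH2Cl2, 0 °C to rt
Reagents that add atoms: iodine, II
Why: Pyridine-mediated α-iodination of the enone (conjugate addition of pyridine, iodination of the enolate, elimination) touches neither the vinyl group nor the stereocentres.

Step 5
Reactants: 7 trans-2-iodo-5-methyl-4-vinylcyclopent-2-en-1-one
Product: 8 trans-2-ethyl-5-methyl-4-vinylcyclopent-2-en-1-one
Conditions: Et2Zn, PdCl2(dppf) (cat.), THF/DMF, 0 °C to rt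
Reagents that add atoms: diethylzinc, CC[Zn]CC
Why: Negishi coupling of an α-iodoenone with an alkylzinc installs the C3 ethyl group under base-free conditions, so C7a is not epimerised; the bidentate phosphine curbs β-hydride elimination.

Step 6
Reactants: 8 trans-2-ethyl-5-methyl-4-vinylcyclopent-2-en-1-one; 2 1-methoxy-1-(trimethylsilyloxy)prop-1-ene
Product: 9 methyl 2-[2-ethyl-4-methyl-3-(trimethylsilyloxy)-5-vinylcyclopent-2-en-1-yl]propanoate
Conditions: Tf2NH (cat.), CH2Cl2, −78 °C; Et3N quench
Reagents that add atoms: none
Why: Mukaiyama–Michael addition: the ketene acetal attacks C3a anti to the adjacent vinyl group, which sets C3a trans to C7a, and silyl transfer fixes the enol ether at C2=C3. C4 forms as a mixture that step 15 erases.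

Step 7
Reactants: 9 methyl 2-[2-ethyl-4-methyl-3-(trimethylsilyloxy)-5-vinylcyclopent-2-en-1-yl]propanoate
Product: 10 methyl 2-[2-ethyl-4-methyl-3-(trifluoromethylsulfonyloxy)-5-vinylcyclopent-2-en-1-yl]propanoate
Conditions: CsF, PhNTf2, DME, rt
Reagents that add atoms: N-phenylbis(trifluoromethanesulfonimide), O=S(=O)(N(c1ccccc1)S(=O)(=O)C(F)(F)F)C(F)(F)F
Why: Fluoride releases the enolate regiospecifically from the silyl enol ether and the triflimide traps it on oxygen; no organolithium is used, so the ester is untouched.

Step 8
Reactants: 10 methyl 2-[2-ethyl-4-methyl-3-(trifluoromethylsulfonyloxy)-5-vinylcyclopent-2-en-1-yl]propanoate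
Product: 11 methyl 2-[2-ethyl-5-formyl-4-methyl-3-(trifluoromethylsulfonyloxy)cyclopent-2-en-1-yl]propanoate
Conditions: OsO4 (cat.), NaIO4, 2,6-lutidine, dioxane/H2O, rt
Reagents that add atoms: osmium tetroxide, O=[Os](=O)(=O)=O (catalytic oxygen carrier); sodium periodate, [Na+].[O-]I(=O)(=O)=O
Why: Lemieux–Johnson cleavage: OsO4 selects the monosubstituted vinyl group over the tetrasubstituted, electron-poor enol triflate, the only other alkene. This is why the cleavage precedes the triflate reduction.

Step 9
Reactants: 11 methyl 2-[2-ethyl-5-formyl-4-methyl-3-(trifluoromethylsulfonyloxy)cyclopent-2-en-1-yl]propanoate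
Product: 12 methyl 2-[2-ethyl-5-formyl-4-methylcyclopent-2-en-1-yl]propanoate
Conditions: Pd(OAc)2 (cat.), PPh3, n-Bu3N, HCO2H, DMF, 60 °C
Reagents that add atoms: none
Why: Palladium-catalysed formate reduction of the enol triflate (oxidative addition, formate-to-hydride exchange, reductive elimination) leaves the alkene at C2=C3 as in the target. The aldehyde and ester are inert, and the all-trans aldehyde is the stable epimer.

Step 10
Reactants: 13 2-ethylprop-2-enal
Product: 15 (E)-3-bromo-2-ethylprop-2-enal, via 2,3-dibromo-2-ethylpropanal 14 (not isolated)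
Conditions: Br2, CH2Cl2, −78 °C; then Et3N, 0 °C
Reagents that add atoms: bromine, BrBr
Why: Bromine addition and E2 loss of HBr give the β-bromoenal. The E isomer (bromine anti to the carbonyl, cis to ethyl) is expected as the thermodynamic product by analogy with the α-methyl series and should be confirmed by NOE.

Step 11
Reactants: 15 (E)-3-bromo-2-ethylprop-2-enal
Product: 16 (E)-1-bromo-2-ethyl-3,3-dimethoxyprop-1-ene
Conditions: MeOSiMe3, Me3SiOTf (cat.), CH2Cl2, −78 °C
Reagents that add atoms: methoxytrimethylsilane, CO[Si](C)(C)C
Why: Silyl-triflate-catalysed acetalisation with the silyl ether of methanol is aprotic and cold, so neither conjugate addition nor vinylic substitution of bromide should compete.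

Step 12
Reactants: 16 (E)-1-bromo-2-ethyl-3,3-dimethoxyprop-1-ene; 12 methyl 2-[2-ethyl-5-formyl-4-methylcyclopent-2-en-1-yl]propanoate
Product: 18 methyl 2-{2-ethyl-5-[(E)-3-ethyl-1-hydroxy-4,4-dimethoxybut-2-enyl]-4-methylcyclopent-2-en-1-yl}propanoate, via alkenyllithium 17 (not isolated)
Conditions: t-BuLi, Et2O, −78 °C; then 12, −78 °C; AcOH quench at −78 °C
Reagents that add atoms: tert-butyllithium, [Li]C(C)(C)C (supplies the lithium of 17 only; no reagent atom other than hydrogen remains in 18)
Why: Bromine–lithium exchange retains the alkene geometry, and the alkenyllithium adds to the aldehyde far faster than to the hindered ester at −78 °C. The cold quench prevents lactonisation of the secondary alkoxide, and the new carbinol centre is removed in step 13.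

Step 13
Reactants: 18 methyl 2-{2-ethyl-5-[(E)-3-ethyl-1-hydroxy-4,4-dimethoxybut-2-enyl]-4-methylcyclopent-2-en-1-yl}propanoate
Product: 19 methyl 2-{2-ethyl-5-[(E)-3-ethyl-4,4-dimethoxybut-2-enoyl]-4-methylcyclopent-2-en-1-yl}propanoate
Conditions: Dess–Martin periodinane, NaHCO3, CH2Cl2, 0 °C to rt
Reagents that add atoms: none
Why: Buffered periodinane oxidation of the allylic alcohol gives the enone without acid that could open the acetal or scramble the alkene.

Step 14
Reactants: 19 methyl 2-{2-ethyl-5-[(E)-3-ethyl-4,4-dimethoxybut-2-enoyl]-4-methylcyclopent-2-en-1-yl}propanoate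
Product: 21 trans-fused 5-ethyl-1-[(E)-2-ethyl-3,3-dimethoxyprop-1-enyl]-1,4,7-trimethyl-4,4a,7,7a-tetrahydrocyclopenta[c]pyran-3(1H)-one, via bromomagnesium alkoxide 20 (not isolated)
Conditions: MeMgBr, CeCl3, THF, −78 °C; then rt
Reagents that add atoms: methylmagnesium bromide, C[Mg]Br
Why: The organocerium reagent adds 1,2 to the β,β-disubstituted enone without enolising C7a. In the staggered transition state with the carbonyl oxygen over the ring, methyl should enter on the side flanked by the C1 methyl, not the side screened by the C3a propanoate arm, which puts the alkenyl group syn to H-7a. The tertiary alkoxide 20 then closes onto the methyl ester on warming.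

Step 15
Reactants: 21 trans-fused 5-ethyl-1-[(E)-2-ethyl-3,3-dimethoxyprop-1-enyl]-1,4,7-trimethyl-4,4a,7,7a-tetrahydrocyclopenta[c]pyran-3(1H)-one
Product: 24 5-(dimethoxymethyl)-3,5-diethyl-1,4,7-trimethyl-3a,4,5,7a-tetrahydro-1H-indene-4-carboxylic acid, via silyl ketene acetal 22 (not isolated), via trimethylsilyl ester 23 (not isolated)
Conditions: LiN(iPr)2, Me3SiCl/Et3N, THF, −78 °C; then toluene, 100–110 °C; then H2O/THF, rt
Reagents that add atoms: chlorotrimethylsilane, C[Si](C)(C)Cl (silicon of 22 and 23 only; none remains in 24)
Why: Deprotonation at C4 and O-silylation give the cyclic ketene acetal 22, whose geometry is fixed by the ring, so both C4 epimers of 21 converge. On heating, 22 undergoes a concerted suprafacial [3,3] shift that forms C4–C5, breaks C7–O and moves the alkene to C6=C7; this is the known ester-enolate Claisen rearrangement of alkenyl lactones (lactone-to-carbocycle ring contraction). The six-membered carbocycle closes through the only array the lactone allows, a twisted boat in which C4 and C7 are the bridgeheads of a bicyclo[2.2.2]octane-like transition state. C4 is controlled by C7: the O–C(=O) bridge stays on the face that the ring oxygen occupied at C7, anti to H-7a, so the carboxyl ends cis to H-3a and the methyl trans. C5 is controlled by the alkene geometry: the ethyl group, cis to C7, points inward under the ring-fusion bond and ends trans to the carboxyl, while the acetal carbon points outward and ends cis to it. The step needs the boat to be reachable: its twist sense is dictated by C7, and with the alkenyl group syn to H-7a this twist keeps the C3a–C7a bond gauche, as the trans-fused cyclopentene requires. The C7 epimer would need the opposite twist and should remain as unchanged lactone. Neutral hydrolysis of silyl ester 23 leaves the acetal intact.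

Step 16
Reactants: 24 5-(dimethoxymethyl)-3,5-diethyl-1,4,7-trimethyl-3a,4,5,7a-tetrahydro-1H-indene-4-carboxylic acid
Product: 25 3,5-diethyl-5-formyl-1,4,7-trimethyl-3a,4,5,7a-tetrahydro-1H-indene-4-carboxylic acid
Conditions: 1 M HCl, THF, rt
Reagents that add atoms: water, O
Why: Acid-catalysed acetal hydrolysis; C5 is quaternary, so the aldehyde cannot epimerise or conjugate. The product may rest as its ring-chain tautomer (hydroxy-γ-lactone), which reopens to the carboxylate aldehyde under the basic conditions of step 17.

Step 17
Reactants: 25 3,5-diethyl-5-formyl-1,4,7-trimethyl-3a,4,5,7a-tetrahydro-1H-indene-4-carboxylic acid; 26 diethyl [(E)-3-phenylprop-2-enyl]phosphonate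
Product: 28 3,5-diethyl-1,4,7-trimethyl-5-[(1E,3E)-4-phenylbuta-1,3-dienyl]-3a,4,5,7a-tetrahydro-1H-indene-4-carboxylic acid, via sodium phosphonate carbanion 27 (not isolated)
Conditions: NaN(SiMe3)2 (excess), THF, −78 °C to rt; then aqueous citric acid
Reagents that add atoms: sodium bis(trimethylsilyl)amide, [Na+].C[Si](C)(C)[N-][Si](C)(C)C (supplies the sodium of 27 only)
Why: Horner–Wadsworth–Emmons olefination: the first equivalent of base forms the carboxylate and frees the aldehyde, and the allylic phosphonate anion 27 adds at its α-carbon and eliminates phosphate to give the new E alkene. The styryl geometry of 26 is retained and no stereocentre is touched.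

## Compound list

1 | methyl propanoate | CCC(=O)OC | starting material
2 | 1-methoxy-1-(trimethylsilyloxy)prop-1-ene (E/Z mixture, geometry without consequence) | CC=C(OC)O[Si](C)(C)C | intermediate
3 | (S)-4-(tert-butyldimethylsilyloxy)cyclopent-2-en-1-one | O=C1C[C@H](O[Si](C)(C)C(C)(C)C)C=C1 | starting material
4 | bromomagnesium 4-(tert-butyldimethylsilyloxy)-3-vinylcyclopent-1-en-1-olate, vinyl trans to silyloxy | Br[Mg]OC1=C[C@H](C=C)[C@@H](O[Si](C)(C)C(C)(C)C)C1 | intermediate (not isolated)
5 | 4-(tert-butyldimethylsilyloxy)-2-methyl-3-vinylcyclopentan-1-one, vinyl trans to both neighbours | O=C1C[C@H](O[Si](C)(C)C(C)(C)C)[C@@H](C=C)[C@@H]1C | intermediate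
6 | trans-5-methyl-4-vinylcyclopent-2-en-1-one | O=C1C=C[C@@H](C=C)[C@@H]1C | intermediate
7 | trans-2-iodo-5-methyl-4-vinylcyclopent-2-en-1-one | O=C1C(I)=C[C@@H](C=C)[C@@H]1C | intermediate
8 | trans-2-ethyl-5-methyl-4-vinylcyclopent-2-en-1-one | O=C1C(CC)=C[C@@H](C=C)[C@@H]1C | intermediate
9 | methyl 2-[2-ethyl-4-methyl-3-(trimethylsilyloxy)-5-vinylcyclopent-2-en-1-yl]propanoate, ring substituents all-trans, propanoate C2 epimers | CCC1=C(O[Si](C)(C)C)[C@@H](C)[C@H](C=C)[C@H]1C(C)C(=O)OC | intermediate
10 | methyl 2-[2-ethyl-4-methyl-3-(trifluoromethylsulfonyloxy)-5-vinylcyclopent-2-en-1-yl]propanoate, all-trans, C2 epimers | CCC1=C(OS(=O)(=O)C(F)(F)F)[C@@H](C)[C@H](C=C)[C@H]1C(C)C(=O)OC | intermediate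
11 | methyl 2-[2-ethyl-5-formyl-4-methyl-3-(trifluoromethylsulfonyloxy)cyclopent-2-en-1-yl]propanoate, all-trans, C2 epimers | CCC1=C(OS(=O)(=O)C(F)(F)F)[C@@H](C)[C@H](C=O)[C@H]1C(C)C(=O)OC | intermediate
12 | methyl 2-[2-ethyl-5-formyl-4-methylcyclopent-2-en-1-yl]propanoate, formyl trans to both neighbours, C2 epimers | CCC1=C[C@@H](C)[C@H](C=O)[C@H]1C(C)C(=O)OC | intermediate
13 | 2-ethylprop-2-enal (2-ethylacrolein) | C=C(CC)C=O | starting material
14 | 2,3-dibromo-2-ethylpropanal (racemic) | BrCC(Br)(CC)C=O | intermediate (not isolated)
15 | (E)-3-bromo-2-ethylprop-2-enal, bromine cis to ethyl | Br/C=C(\CC)C=O | intermediate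
16 | (E)-1-bromo-2-ethyl-3,3-dimethoxyprop-1-ene | Br/C=C(\CC)C(OC)OC | intermediate
17 | (E)-(2-ethyl-3,3-dimethoxyprop-1-enyl)lithium, lithium cis to ethyl | [Li]/C=C(\CC)C(OC)OC | intermediate (not isolated)
18 | methyl 2-{2-ethyl-5-[(E)-3-ethyl-1-hydroxy-4,4-dimethoxybut-2-enyl]-4-methylcyclopent-2-en-1-yl}propanoate, carbinol and C2 epimers | CCC1=C[C@@H](C)[C@H](C(O)/C=C(\CC)C(OC)OC)[C@H]1C(C)C(=O)OC | intermediate
19 | methyl 2-{2-ethyl-5-[(E)-3-ethyl-4,4-dimethoxybut-2-enoyl]-4-methylcyclopent-2-en-1-yl}propanoate, C2 epimers | CCC1=C[C@@H](C)[C@H](C(=O)/C=C(\CC)C(OC)OC)[C@H]1C(C)C(=O)OC | intermediate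
20 | bromomagnesium tertiary alkoxide from methyl addition to 19, alkenyl syn to H-7a after closure | CCC1=C[C@@H](C)[C@H]([C@](C)(O[Mg]Br)/C=C(\CC)C(OC)OC)[C@H]1C(C)C(=O)OC | intermediate (not isolated)
21 | 5-ethyl-1-[(E)-2-ethyl-3,3-dimethoxyprop-1-enyl]-1,4,7-trimethyl-4,4a,7,7a-tetrahydrocyclopenta[c]pyran-3(1H)-one, trans-fused, alkenyl cis to H-7a, C4 epimers | CCC1=C[C@@H](C)[C@@H]2[C@@](C)(/C=C(\CC)C(OC)OC)OC(=O)C(C)[C@@H]12 | intermediate
22 | 3-trimethylsilyloxy ketene acetal of 21 | CCC1=C[C@@H](C)[C@@H]2[C@@](C)(/C=C(\CC)C(OC)OC)OC(O[Si](C)(C)C)=C(C)[C@@H]12 | intermediate (not isolated)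
23 | trimethylsilyl ester of 24 | CCC1=C[C@@H](C)[C@@H]2C(C)=C[C@@](C(OC)OC)(CC)[C@](C)(C(=O)O[Si](C)(C)C)[C@@H]12 | intermediate (not isolated)
24 | 5-(dimethoxymethyl)-3,5-diethyl-1,4,7-trimethyl-3a,4,5,7a-tetrahydro-1H-indene-4-carboxylic acid, trans-fused, CO2H cis to H-3a and to the acetal carbon | CCC1=C[C@@H](C)[C@@H]2C(C)=C[C@@](C(OC)OC)(CC)[C@](C)(C(=O)O)[C@@H]12 | intermediate
25 | 3,5-diethyl-5-formyl-1,4,7-trimethyl-3a,4,5,7a-tetrahydro-1H-indene-4-carboxylic acid, same configuration (may rest as the hydroxy-lactone tautomer) | CCC1=C[C@@H](C)[C@@H]2C(C)=C[C@@](C=O)(CC)[C@](C)(C(=O)O)[C@@H]12 | intermediate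
26 | diethyl [(E)-3-phenylprop-2-enyl]phosphonate | CCOP(=O)(C/C=C/c1ccccc1)OCC | starting material
27 | sodium α-carbanion of 26 | [Na+].CCOP(=O)([CH-]/C=C/c1ccccc1)OCC | intermediate (not isolated)
28 | 3,5-diethyl-1,4,7-trimethyl-5-[(1E,3E)-4-phenylbuta-1,3-dienyl]-3a,4,5,7a-tetrahydro-1H-indene-4-carboxylic acid, trans-fused, C1 methyl cis to H-7a, CO2H cis to H-3a and to the dienyl group | CCC1=C[C@@H](C)[C@@H]2C(C)=C[C@@](/C=C/C=C/c3ccccc3)(CC)[C@](C)(C(=O)O)[C@@H]12 | target

## Step count and least certain steps

Total: 17 steps. Longest linear sequence: 14 steps from **3** (steps 2–9 and 12–17). Steps 1, 10 and 11 are side branches.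

**Step 15 (key step).** The rearrangement may be too slow to compete with loss of the ketene acetal (oxygen-to-carbon silyl migration, or hydrolysis back to **21**). The boat must form two adjacent quaternary carbons with the ethyl group turned inward under the C3a–C7a bond, close to H-7a. Fallback: the C4–C5 bond is made by an acyclic Ireland–Claisen rearrangement and the ring is closed afterwards by metathesis. This sets out from aldehyde **12** and alkenyllithium **17**. MeMgBr gives the secondary alcohol F1, periodinane oxidation the methyl ketone F2, and Wittig methylenation the isopropenyl ester F3. LiOH hydrolysis gives the acid F4, which is esterified (carbodiimide, DMAP) with the allylic alcohol F5, obtained from **17** and paraformaldehyde, to give the allyl ester F6. Enolisation, silylation and warming give the diene acid F7, which carries both quaternary centres. Ring-closing metathesis of its vinyl and isopropenyl groups (second-generation Grubbs catalyst) returns to the route at **24**. The price is that the relay from C7 is lost: the chair transition state and the poorly controlled ketene acetal geometry would give diastereomers that have to be separated.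

**Step 14.** Facial discrimination in the methyl addition may be poor. The alkenyl group of **19** may itself prefer the less hindered side of the carbonyl and cancel the preference of the nucleophile, which would give the C7 epimer that cannot rearrange. Fallback: the methyl group is added to a ketone whose other substituent is slim, and the trisubstituted alkene is built afterwards. This sets out from **12**. But-1-ynyllithium gives the propargylic alcohol F8 and periodinane oxidation the ynone F9. MeMgBr/CeCl3 then adds from the side flanked by the C1 methyl, and the alkoxide closes to the butynyl lactone F10. Syn-hydrozirconation with Cp2Zr(H)Cl places zirconium on the alkyne carbon remote from C7, and iodine gives the iodoalkenyl lactone F11 with ethyl cis to C7. Suzuki–Miyaura coupling with the dienylboronate F12 (from pinacolborane and (E)-but-1-en-3-ynylbenzene) gives the trienyl lactone F13. The ketene acetal rearrangement of F13, run as in step 15, returns to the route at **28**.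

**Step 2.** Proton transfer within enolate **4** before methylation would lead to β-elimination of the silyloxy group and to over-methylation. Fallback: the methyl group is introduced after the elimination. This sets out from **3**. Conjugate vinyl addition with Me3SiCl and aqueous work-up give the ketone F14, DBU gives the enone F15, and kinetic α′-deprotonation with LiN(iPr)2 followed by MeI (anti to the vinyl group) returns to the route at **6**.

**Step 10.** The elimination is not stereospecific by mechanism, so the isomer with bromine cis to the formyl group may form, or the geometry may scramble. That would invert C5 in step 15. Fallback: the butynyl route described under step 14, which needs no preformed alkenyl bromide and fixes the geometry by syn-hydrozirconation. It sets out from **12** and returns at **28**.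

**Step 17.** Addition and elimination may be slow at the neopentyl aldehyde, which is held back as its lactol; attack through the γ-carbon of the ambident anion and incomplete E selectivity may follow. Fallback: the diene is assembled by cross-coupling. This sets out from **25**. The Ohira–Bestmann reagent (K2CO3, MeOH) gives the alkyne acid F16; Cp2Zr(H)Cl in excess, then iodine, gives the (E)-iodoalkene acid F17; Suzuki–Miyaura coupling with (E)-2-phenylvinylboronic acid (Pd(PPh3)4, K3PO4) returns to the route at **28**.

## Further compounds

F1 | step 15 | methyl 2-[2-ethyl-5-(1-hydroxyethyl)-4-methylcyclopent-2-en-1-yl]propanoate (carbinol and C2 epimers) | CCC1=C[C@@H](C)[C@H](C(C)O)[C@H]1C(C)C(=O)OC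
F2 | step 15 | methyl 2-[5-acetyl-2-ethyl-4-methylcyclopent-2-en-1-yl]propanoate | CCC1=C[C@@H](C)[C@H](C(C)=O)[C@H]1C(C)C(=O)OC
F3 | step 15 | methyl 2-[2-ethyl-4-methyl-5-(prop-1-en-2-yl)cyclopent-2-en-1-yl]propanoate | CCC1=C[C@@H](C)[C@H](C(C)=C)[C@H]1C(C)C(=O)OC
F4 | step 15 | 2-[2-ethyl-4-methyl-5-(prop-1-en-2-yl)cyclopent-2-en-1-yl]propanoic acid | CCC1=C[C@@H](C)[C@H](C(C)=C)[C@H]1C(C)C(=O)O
F5 | step 15 | (E)-3-ethyl-4,4-dimethoxybut-2-en-1-ol | OC/C=C(\CC)C(OC)OC
F6 | step 15 | (E)-3-ethyl-4,4-dimethoxybut-2-enyl 2-[2-ethyl-4-methyl-5-(prop-1-en-2-yl)cyclopent-2-en-1-yl]propanoate | CCC1=C[C@@H](C)[C@H](C(C)=C)[C@H]1C(C)C(=O)OC/C=C(\CC)C(OC)OC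
F7 | step 15 | 3-(dimethoxymethyl)-3-ethyl-2-[2-ethyl-4-methyl-5-(prop-1-en-2-yl)cyclopent-2-en-1-yl]-2-methylpent-4-enoic acid (diastereomer leading to 24) | CCC1=C[C@@H](C)[C@H](C(C)=C)[C@H]1[C@@](C)(C(=O)O)[C@](CC)(C=C)C(OC)OC
F8 | step 14 | methyl 2-[2-ethyl-5-(1-hydroxypent-2-ynyl)-4-methylcyclopent-2-en-1-yl]propanoate (carbinol and C2 epimers) | CCC1=C[C@@H](C)[C@H](C(O)C#CCC)[C@H]1C(C)C(=O)OC
F9 | step 14 | methyl 2-[2-ethyl-4-methyl-5-(pent-2-ynoyl)cyclopent-2-en-1-yl]propanoate | CCC1=C[C@@H](C)[C@H](C(=O)C#CCC)[C@H]1C(C)C(=O)OC
F10 | step 14 | 1-(but-1-ynyl)-5-ethyl-1,4,7-trimethyl-4,4a,7,7a-tetrahydrocyclopenta[c]pyran-3(1H)-one (trans-fused, alkynyl cis to H-7a) | CCC1=C[C@@H](C)[C@@H]2[C@@](C)(C#CCC)OC(=O)C(C)[C@@H]12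
F11 | step 14 | 5-ethyl-1-(2-iodobut-1-enyl)-1,4,7-trimethyl-4,4a,7,7a-tetrahydrocyclopenta[c]pyran-3(1H)-one (ethyl cis to C7) | CCC1=C[C@@H](C)[C@@H]2[C@@](C)(/C=C(\CC)I)OC(=O)C(C)[C@@H]12
F12 | step 14 | 4,4,5,5-tetramethyl-2-[(1E,3E)-4-phenylbuta-1,3-dienyl]-1,3,2-dioxaborolane | CC1(C)OB(/C=C/C=C/c2ccccc2)OC1(C)C
F13 | step 14 | 5-ethyl-1-[(1E,3E,5E)-2-ethyl-6-phenylhexa-1,3,5-trienyl]-1,4,7-trimethyl-4,4a,7,7a-tetrahydrocyclopenta[c]pyran-3(1H)-one | CCC1=C[C@@H](C)[C@@H]2[C@@](C)(/C=C(\CC)/C=C/C=C/c3ccccc3)OC(=O)C(C)[C@@H]12
F14 | step 2 | trans-4-(tert-butyldimethylsilyloxy)-3-vinylcyclopentan-1-one | O=C1C[C@H](O[Si](C)(C)C(C)(C)C)[C@@H](C=C)C1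
F15 | step 2 | 4-vinylcyclopent-2-en-1-one (single enantiomer) | O=C1C=C[C@@H](C=C)C1
F0 | step 10 | none | none
F16 | step 17 | 3,5-diethyl-5-ethynyl-1,4,7-trimethyl-3a,4,5,7a-tetrahydro-1H-indene-4-carboxylic acid | CCC1=C[C@@H](C)[C@@H]2C(C)=C[C@@](C#C)(CC)[C@](C)(C(=O)O)[C@@H]12
F17 | step 17 | 3,5-diethyl-5-[(E)-2-iodovinyl]-1,4,7-trimethyl-3a,4,5,7a-tetrahydro-1H-indene-4-carboxylic acid | CCC1=C[C@@H](C)[C@@H]2C(C)=C[C@@](/C=C/I)(CC)[C@](C)(C(=O)O)[C@@H]12
A1 | alternative 1 | methyl (2E,6Z)-7-iodo-5-methyl-4-(2-methyl-1,3-dioxolan-2-yl)nona-2,6-dienoate | CC/C(I)=C/[C@@H](C)[C@H](C1(C)OCCO1)/C=C/C(=O)OC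
A2 | alternative 1 | methyl 2-[2-ethyl-4-methyl-5-(2-methyl-1,3-dioxolan-2-yl)cyclopent-2-en-1-yl]acetate | CCC1=C[C@@H](C)[C@H](C2(C)OCCO2)[C@H]1CC(=O)OC
A3 | alternative 2 | methyl (4Z,6E)-2-(but-1-ynyl)-3-(tert-butyldimethylsilyloxymethyl)-3-ethyl-2,5-dimethylocta-4,6-dienoate | CCC#C[C@@](C)(C(=O)OC)[C@@](CC)(CO[Si](C)(C)C(C)(C)C)/C=C(C)\C=C\C
A4 | alternative 2 | methyl 5-(tert-butyldimethylsilyloxymethyl)-3,5-diethyl-1,4,7-trimethyl-2-oxo-2,4,5,7a-tetrahydro-1H-indene-4-carboxylate | CCC1=C2[C@@](C)(C(=O)OC)[C@@](CC)(CO[Si](C)(C)C(C)(C)C)C=C(C)[C@H]2[C@H](C)C1=O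
A5 | alternative 3 | methyl (3E,6E)-3-ethyl-2-{2-ethyl-5-[(Z)-1-iodoprop-1-en-2-yl]-4-methylcyclopent-2-en-1-yl}-2-methyl-7-phenylhepta-3,6-dienoate | CCC1=C[C@@H](C)[C@H](/C(C)=C\I)[C@H]1[C@@](C)(C(=O)OC)/C(CC)=C/C/C=C/c1ccccc1
A6 | alternative 3 | methyl ester of 28 | CCC1=C[C@@H](C)[C@@H]2C(C)=C[C@@](/C=C/C=C/c3ccccc3)(CC)[C@](C)(C(=O)OC)[C@@H]12
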